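The pitfall on a plate of ligand exchanges is to read the charge of incoming ligand as the yield of complex with two exchanged, when each unit of that product costs two incoming ligands. So we keep a ledger of incoming ligand, which Saturday's and Friday's flasks charge short of full exchange; in those flasks it is the limiting reagent.

| flask | starting complex | incoming ligand | leaving ligand | remark | time |
|---|---|---|---|---|---|
| epsilon | 0.25 M | 0.125 M | 0.34 M | run made earlier |  |
| Saturday's | 0.25 M | 0.125 M | 0.500 M |  | 30 h |
| Friday's | 0.25 M | 0.375 M | 0.500 M |  | 30 h |
| Sunday's | 0.25 M | 1.00 M | 0.500 M |  | 30 h |

epsilon run (percent of the starting complex charged)

| time / h | complex with two exchanged / % | complex with one exchanged / % |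
|---|---|---|
| 0.833 | 0 | 3.5 |
| 2.00 | 0.6 | 2.7 |
| 5.00 | 1.5 | 4.9 |
| 10.0 | 1.0 | 11.5 |

(each reading ± 1 percentage point)

- percent here means starting complex units held: one self-condensation product or side product counts as two
- the numbers in the tables scatter with a standard deviation of 1 percentage point
- steps thought possible: starting complex + incoming ligand -> leaving ligand + complex with one exchanged; complex with one exchanged + incoming ligand -> leaving ligand + complex with two exchanged; 2 starting complex -> self-condensation product; starting complex + complex with one exchanged -> side product
- no earlier run changes the charge of leaving ligand; that part of a forecast is a guess
- no earlier run changes the charge of incoming ligand; that part of a forecast is a guess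

1. complex with two exchanged at the end, in percent of the starting complex charged, for each flask in turn (Saturday's, Friday's, Sunday's)

The epsilon run has the charges of Saturday's flask, except for leaving ligand. At 10.0 h its books read as follows: 11.5% of complex with one exchanged cost one ligand each, and 1.0% of complex with two exchanged cost two each. So, as a reading, ligand worth 13.5% of the starting complex charged has been spent, out of a budget of 50.0%. Side product also holds ligand, but that entry was not read.

We carry one quantity, 25.0% for Saturday's flask: the ceiling, incoming ligand charged over twice the starting complex charged. It is 75.0% for Friday's flask. For Sunday's flask it is 200%, so there the ligand exceeds what the complex can take, and starting complex becomes the limiting reagent.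

The ceiling caps the books and says nothing of the pace. In the epsilon ledger, complex with two exchanged had taken, as a reading, 14.8% of the ligand spent, so we expect Saturday's flask to end far beneath its ceiling at 30 h.

The forecast gives 4%, 23% and 63% for Saturday's, Friday's and Sunday's flasks, and its maker chose to “shade the forecasts down slightly”.

The flasks give 5.77%, 32.2% and 84.4%, in the same order.

    starting complex + incoming ligand → leaving ligand + complex with one exchanged (k = 0.00221 M⁻¹ min⁻¹)
    complex with one exchanged + incoming ligand → leaving ligand + complex with two exchanged (k = 0.00355 M⁻¹ min⁻¹)
    2 starting complex → self-condensation product (k = 8.81 × 10⁻⁶ M⁻¹ min⁻¹)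
    starting complex + complex with one exchanged → side product (k = 2.10 × 10⁻⁴ M⁻¹ min⁻¹)

Saturday's 5.77% stands well under its ceiling of 25.0%, and Friday's 32.2% stands under its ceiling of 75.0%. Part of Friday's gap comes from two things acting together, the falling level of incoming ligand and the time allowed. With the level held at its charge, Friday's flask shows 54.4% at 30.0 h. Given 300 h instead, it shows 65.6%, still under the ceiling, beside 14.0% of complex with one exchanged and 0.690% of the incoming ligand charged.

(The readings stem from a simulated flask with made-up constants; the scatter is artificial.)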